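The dihydrofuran ring is cut at O1–C7a and C2–C3. The fluorine-bearing C7a of 5-acetyl-2-fluorobenzaldehyde lies para to the C5 acetyl group, so it is an SNAr site, and C3 is the aldehyde carbon. In one flask, a CrCl3/salen-catalysed asymmetric allylation with a 3-acetoxy-2-(methoxycarbonyl)allyl bromide forms C2–C3 and both ring stereocentres. Fluoride then releases the C3 alkoxide, the acetyl group shifts from O-C2 to O-C3, and the freed C2 alkoxide displaces fluoride to close the ring. The vicinal C2/C3 dioxygenation, the acrylate and the C3 acetate thus arrive together. Ketone reduction and tigloylation finish the synthesis.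

Key step: step 4

Remark: ring atoms are numbered as in 1-benzofuran (O1, C2, C3, C3a, C4–C7, C7a); the C=C geometry of 4 and 5 is drawn as the expected major isomer and is not carried into the product; the sense of induction of the salen ligand is to be established on the first run, and the antipode of the oxazaborolidine is assigned by analogy with simple aryl methyl ketones.

Step 1
Reactants: 1 methyl propanoate; 2 methyl formate
Product: 4 methyl (E)-3-acetoxy-2-methylprop-2-enoate, via sodium enolate 3 (not isolated)
Conditions: NaH, cat. MeOH, THF, 0 °C to rt; then AcCl, 0 °C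
Reagents that add atoms: acetyl chloride, CC(Cl)=O
Why: Crossed Claisen condensation of the ester enolate with the non-enolisable formate is driven by formation of the stabilised formyl-ester enolate 3, which the hard acyl chloride should acylate on oxygen to give the push-pull enol acetate with the acetoxy group trans to the ester.

Step 2
Reactants: 4 methyl (E)-3-acetoxy-2-methylprop-2-enoate
Product: 5 methyl (Z)-3-acetoxy-2-(bromomethyl)prop-2-enoate
Conditions: NBS, AIBN (cat.), PhCF3, 80 °C
Reagents that add atoms: N-bromosuccinimide, O=C1CCC(=O)N1Br
Why: Wohl–Ziegler bromination should act on the 2-methyl group, the only allylic C–H position, and the allyl radical should take up bromine at CH2 so that the conjugated enol acetate is kept (the Z descriptor reflects only the changed CIP priority).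

Step 3
Reactants: 6 5-bromo-2-fluorobenzaldehyde
Product: 8 5-acetyl-2-fluorobenzaldehyde, via enol ether 7 (not isolated)
Conditions: tributyl(1-ethoxyethenyl)stannane, PdCl2(PPh3)2 (3 mol %), toluene, 100 °C; then 1 M HCl, THF, rt
Reagents that add atoms: tributyl(1-ethoxyethenyl)stannane, CCCC[Sn](CCCC)(CCCC)C(=C)OCC; water, O
Why: Stille coupling of the acetyl-anion equivalent should occur at C–Br only (C–F and the aldehyde are inert to zerovalent palladium under these conditions), and mild acid hydrolysis of the enol ether gives the methyl ketone.

Step 4
Reactants: 5 methyl (Z)-3-acetoxy-2-(bromomethyl)prop-2-enoate; 8 5-acetyl-2-fluorobenzaldehyde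
Product: 12 methyl 2-[(2S,3S)-3-acetoxy-5-acetyl-2,3-dihydro-1-benzofuran-2-yl]prop-2-enoate, via silyl ether adduct 9 (not isolated), via hydroxy acetate 10 (not isolated), via rearranged acetate 11 (not isolated)
Conditions: CrCl3 (10 mol %), Mn (3 equiv), trans-N,N'-bis(3,5-di-tert-butylsalicylidene)cyclohexane-1,2-diamine (10 mol %, whichever enantiomer gives the (3S,4S)-adduct 9), Et3N (20 mol %), Me3SiCl (1.5 equiv), MeCN, rt; then DMF, CsF (3 equiv), 40 °C, same flask
Reagents that add atoms: none
Why: Divalent chromium, kept in turnover by Mn and Me3SiCl, inserts into the C–Br bond of 5 and the allylchromium species adds through its acetoxy-bearing γ-carbon to the aldehyde of 8 (C2–C3 bond, silyl ether 9); fluoride then frees the C3 alkoxide (10), a 1,2-acyl shift through a five-membered orthoester anion moves the acetyl group to O-C3 (11), and the freed C2 alkoxide displaces the aryl fluoride (O1–C7a bond), the expelled fluoride carrying on the desilylation. The closest known reaction types are the catalytic asymmetric Nozaki–Hiyama–Kishi allylation (known with CrCl3/salen catalysts for 3-acyloxyallyl halides, syn-selective, and with CrCl2/bis(oxazoline) catalysts for 2-(alkoxycarbonyl)allyl bromides), the vicinal O-to-O acyl migration of diol monoesters, and the fluoride-mediated SNAr of silyl ethers with acyl-activated aryl fluorides. The dihydrofuran ring closes by 5-exo-trig addition of O to C7a followed by loss of fluoride from the Meisenheimer anion that the para acetyl group stabilises. C3 is set by the salen ligand (Re-face addition to the aldehyde) and C2 by the syn topicity of the addition, expected both from the open transition state of the salen-bound allylchromium and from a closed one in which the acetoxy group sits cis to CH2Cr (trans to the ester); the acyl shift and the SNAr step touch neither centre, so the syn adduct becomes the cis-2,3-disubstituted ring. The step needs aldehyde-over-ketone chemoselectivity, which allylchromium reagents have, and ring closure through O-C2 alone, which is secured because the C3 alkoxide could reach C7a only through a four-membered ring and is capped by the migrating acetyl group while the irreversible SNAr drains the acyl-shift equilibrium.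

Step 5
Reactants: 12 methyl 2-[(2S,3S)-3-acetoxy-5-acetyl-2,3-dihydro-1-benzofuran-2-yl]prop-2-enoate
Product: 13 methyl 2-[(2S,3S)-3-acetoxy-5-[(1S)-1-hydroxyethyl]-2,3-dihydro-1-benzofuran-2-yl]prop-2-enoate
Conditions: (R)-Me-CBS (20 mol %), BH3·SMe2 (0.7 equiv), CH2Cl2, −30 °C; MeOH quench
Reagents that add atoms: none
Why: Corey–Bakshi–Shibata reduction should deliver hydride to the Re face of the aryl methyl ketone (aryl as the large, methyl as the small group) and set the (S)-carbinol under catalyst control, independent of the remote ring centres, while the catalysed ketone reduction at low temperature outruns hydroboration of the electron-poor acrylate and leaves both esters alone.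

Step 6
Reactants: 13 methyl 2-[(2S,3S)-3-acetoxy-5-[(1S)-1-hydroxyethyl]-2,3-dihydro-1-benzofuran-2-yl]prop-2-enoate
Product: 14 (1S)-1-[(2S,3S)-3-acetoxy-2-(3-methoxy-3-oxoprop-1-en-2-yl)-2,3-dihydro-1-benzofuran-5-yl]ethyl (2E)-2-methylbut-2-enoate
Conditions: (E)-2-methylbut-2-enoyl chloride, pyridine, CH2Cl2, 0 °C to rt
Reagents that add atoms: (E)-2-methylbut-2-enoyl chloride, C/C=C(\C)C(Cl)=O
Why: Acylation of the secondary benzylic alcohol by the acid chloride with pyridine as a weakly nucleophilic base breaks no bond at the carbinol carbon (retention), keeps the stable E geometry of the tigloyl group, and avoids strongly nucleophilic amine catalysts that could open the allylic aryl ether by SN2′ attack on the acrylate.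

Compound list
1 | methyl propanoate | CCC(=O)OC | starting material
2 | methyl formate | COC=O | starting material
3 | sodium 3-methoxy-2-methyl-3-oxoprop-1-en-1-olate (geometry mobile) | COC(=O)C(C)=C[O-].[Na+] | intermediate
4 | methyl (E)-3-acetoxy-2-methylprop-2-enoate | CC(=O)O/C=C(\C)C(=O)OC | intermediate
5 | methyl (Z)-3-acetoxy-2-(bromomethyl)prop-2-enoate | CC(=O)O/C=C(\CBr)C(=O)OC | intermediate
6 | 5-bromo-2-fluorobenzaldehyde | O=Cc1cc(Br)ccc1F | starting material
7 | 5-(1-ethoxyethenyl)-2-fluorobenzaldehyde | C=C(OCC)c1ccc(F)c(C=O)c1 | intermediate
8 | 5-acetyl-2-fluorobenzaldehyde | CC(=O)c1ccc(F)c(C=O)c1 | intermediate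
9 | methyl (3S,4S)-3-acetoxy-4-(5-acetyl-2-fluorophenyl)-2-methylidene-4-[(trimethylsilyl)oxy]butanoate | C=C(C(=O)OC)[C@H](OC(C)=O)[C@@H](O[Si](C)(C)C)c1cc(C(C)=O)ccc1F | intermediate
10 | methyl (3S,4S)-3-acetoxy-4-(5-acetyl-2-fluorophenyl)-4-hydroxy-2-methylidenebutanoate | C=C(C(=O)OC)[C@H](OC(C)=O)[C@@H](O)c1cc(C(C)=O)ccc1F | intermediate
11 | methyl (3S,4S)-4-acetoxy-4-(5-acetyl-2-fluorophenyl)-3-hydroxy-2-methylidenebutanoate | C=C(C(=O)OC)[C@H](O)[C@@H](OC(C)=O)c1cc(C(C)=O)ccc1F | intermediate
12 | methyl 2-[(2S,3S)-3-acetoxy-5-acetyl-2,3-dihydro-1-benzofuran-2-yl]prop-2-enoate | C=C(C(=O)OC)[C@@H]1Oc2ccc(C(C)=O)cc2[C@@H]1OC(C)=O | intermediate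
13 | methyl 2-[(2S,3S)-3-acetoxy-5-[(1S)-1-hydroxyethyl]-2,3-dihydro-1-benzofuran-2-yl]prop-2-enoate | C=C(C(=O)OC)[C@@H]1Oc2ccc([C@H](C)O)cc2[C@@H]1OC(C)=O | intermediate
14 | (1S)-1-[(2S,3S)-3-acetoxy-2-(3-methoxy-3-oxoprop-1-en-2-yl)-2,3-dihydro-1-benzofuran-5-yl]ethyl (2E)-2-methylbut-2-enoate | C=C(C(=O)OC)[C@@H]1Oc2ccc([C@H](C)OC(=O)/C(C)=C/C)cc2[C@@H]1OC(C)=O | target

Total steps: 6. Longest linear sequence: 5 steps (steps 1, 2, 4, 5, 6).

Steps most likely to fail

Step 4 carries the most risk. The doubly functionalised allylchromium species may add with poor facial or simple diastereoselectivity, and the electron-poor aldehyde may dimerise reductively. In the second stage the C3 alkoxide may lactonise onto the acrylate ester instead of taking up the acetyl group, or acetic acid may be lost across C2–C3 of the product to give the aromatic benzofuran. The fallback replaces the organochromium addition by a closed, stereospecific allylboration under Brønsted acid catalysis and sets out from 5 and 8. Borylation of 5 with B2pin2 under Pd2(dba)3 (THF, 50 °C) should give methyl (E)-3-acetoxy-2-[(4,4,5,5-tetramethyl-1,3,2-dioxaborolan-2-yl)methyl]prop-2-enoate F1, in which the acetoxy group is cis to CH2B. Addition of F1 to 8 under the chiral phosphoric acid (R)-TRIP (5 mol %, toluene, −30 °C; antipode chosen by analogy for Re-face addition) should pass through a chair transition state that turns this geometry into the syn adduct methyl (3S,4S)-3-acetoxy-4-(5-acetyl-2-fluorophenyl)-2-methylidene-4-[(4,4,5,5-tetramethyl-1,3,2-dioxaborolan-2-yl)oxy]butanoate F2. Cs2CO3 in DMF, added to the same flask, cleaves the B–O bond to 10, and the acyl shift (11) and the SNAr closure follow as before. The fallback comes back to the route at 12 and still makes C2–C3 and O1–C7a in one flask.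

Step 2 is next. The bromine radical may add to the enol acetate double bond and start oligomerisation, hydrogen abstraction from the electron-poor methyl group may be slow, and HBr formed in the flask may cleave the enol acetate. The fallback builds the C–Br bond from a C–O bond that is in place before the enol acetate is made, and sets out from 2. Silylation of commercial methyl 3-hydroxypropanoate (TBSCl, imidazole) gives methyl 3-[(tert-butyldimethylsilyl)oxy]propanoate F3. LDA at −78 °C followed by methyl formate 2 should give the formyl-ester enolate lithium 2-{[(tert-butyldimethylsilyl)oxy]methyl}-3-methoxy-3-oxoprop-1-en-1-olate F4. Acetyl chloride turns it into the enol acetate methyl (E)-3-acetoxy-2-{[(tert-butyldimethylsilyl)oxy]methyl}prop-2-enoate F5, and Ph3PBr2 in CH2Cl2 converts the silyl ether directly into the bromide, so the fallback comes back to the route at 5.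

Step 5 is third. Borane may hydroborate or reduce the acrylate in competition with the ketone, and catalyst control may be eroded on the electron-rich ketone. The fallback changes from a boron hydride to biocatalysis and sets out from 12: an (S)-selective NADPH-dependent ketoreductase (alcohol dehydrogenase class) with isopropanol as the hydride source in phosphate buffer (pH 7) with DMSO as cosolvent at 30 °C should reduce only the aryl methyl ketone and leave the acrylate and both esters alone. It comes back to the route at 13 and makes no new compound.

Further compounds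
F1 | step 4 | methyl (E)-3-acetoxy-2-[(4,4,5,5-tetramethyl-1,3,2-dioxaborolan-2-yl)methyl]prop-2-enoate | CC(=O)O/C=C(\CB1OC(C)(C)C(C)(C)O1)C(=O)OC
F2 | step 4 | methyl (3S,4S)-3-acetoxy-4-(5-acetyl-2-fluorophenyl)-2-methylidene-4-[(4,4,5,5-tetramethyl-1,3,2-dioxaborolan-2-yl)oxy]butanoate | C=C(C(=O)OC)[C@H](OC(C)=O)[C@@H](OB1OC(C)(C)C(C)(C)O1)c1cc(C(C)=O)ccc1F
F3 | step 2 | methyl 3-[(tert-butyldimethylsilyl)oxy]propanoate | COC(=O)CCO[Si](C)(C)C(C)(C)C
F4 | step 2 | lithium 2-{[(tert-butyldimethylsilyl)oxy]methyl}-3-methoxy-3-oxoprop-1-en-1-olate (geometry mobile) | COC(=O)C(CO[Si](C)(C)C(C)(C)C)=C[O-].[Li+]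
F5 | step 2 | methyl (E)-3-acetoxy-2-{[(tert-butyldimethylsilyl)oxy]methyl}prop-2-enoate | CC(=O)O/C=C(\CO[Si](C)(C)C(C)(C)C)C(=O)OC
F0 | step 5 | none | none
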